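Follow one molecule of right-handed substrate and ask which exit it takes: inversion into the left-handed form, or direct reaction with the partner.

in all of them: left-handed substrate 0.050 M; solid reagent 2.50 equiv; right-handed substrate 0.050 M; time 4.0 d
- violet: temperature 10 °C
- ochre: temperature 25 °C

- partner is single-handed; left-handed substrate and right-handed substrate are mirror images of each other, charged as a racemate, each of them at the stated concentration
- solid, in amounts per volume of the solution: solid reagent
- the list of constants is for 25 °C, to be carried to other temperatures by the activation energies
- at the start none of the solid reagent is in solution
- an excess is the difference of the two amounts in percent of their sum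
- an excess is below zero if the other one leads
- the handed part of partner does not stay in what it makes, so the products of the two hands are mirror images too

- the flask with the highest excess of left-handed product over right-handed product ("all alike" if they lie within 1.5 percentage points) (violet / ochre / all alike)
- excess of left-handed product over right-handed product at the end, violet
- excess of left-handed product over right-handed product at the end, ochre

The solid reagent amounts to 0.125 M in each flask, and I write c = 0.050 M for the left-handed charge and B for the partner. I reckon up the ladder of times, in ochre first. While solid lasts, dissolving balances decomposition at B = 34.6 mM. That takes about 1.64 h. At this level left-handed substrate lives 1.20 h, and the selectivity factor is 54.5, so I count the first c of product as left-handed.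

Slowest in ochre is the draining of right-handed substrate, at a = 0.0462 /h, a time of 21.6 h. While partner stands at this level, inversion counts as left-handed product, since partner takes left-handed substrate at 0.831 /h, faster than inversion's 0.031 /h feeds it. My carried quantity is the leak φ, the share of draining right-handed substrate that reacts directly instead of inverting: the direct rate over a, 0.329 in ochre.

At 10 °C in violet the constants become 0.00302 /h for inversion, 0.0925 /M/h for direct reaction and 0.0178 /h for decomposition. So while solid lasts in violet B = 42.4 mM, a = 0.00694 /h and φ = 0.565.

Reagent beyond c is 0.0750 M. I split it between draining and decomposition, assuming a mean right-handed level 0.0375 M, midway between the charge and half of it. This gives late product L = 0.0209 M in ochre and 0.0192 M in violet. The excess is then 1 − 2φL/(c + L): 68.6% in violet and 80.6% in ochre, so I name ochre.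

The forecast also names ochre, but with lower numbers than mine: 63% in violet and 72% in ochre. Its ground: “Warming favours racemisation strongly because of its high activation energy”.

    partner + right-handed substrate → right-handed product (k1 = 0.44 /M/h, Ea1 = 73.0 kJ/mol)
    solid reagent ⇌ partner, rate k2*(cs2 - [partner]) while solid is left; crystals form when [partner] > cs2 (cs2 = 44 mM, k2 = 0.48 /h)
    partner → decomposed reagent (k3 = 0.13 /h, Ea3 = 93.0 kJ/mol)
    partner + left-handed substrate → left-handed product (k4 = 24 /M/h, Ea4 = 47.0 kJ/mol)
    left-handed substrate ⇌ right-handed substrate (k5 = 0.031 /h, Ea5 = 109 kJ/mol)
    (constants at 25 °C)

The simulation puts ochre highest, with 71.6% in violet and 82.2% in ochre, both higher than the forecast. At 4.00 d right-handed product stands at 9.82% in violet and 6.56% in ochre. Set against the product beyond the left-handed charge, that reads as a leak of 0.512 in violet, beside φ = 0.565, and 0.279 in ochre, beside φ = 0.329.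

A neighbour of ochre charged with 1.00 equiv of solid reagent has 0 M beyond c, so in my reckoning φ acts on no late product and the excess should stand near the value the selectivity factor gives, 96.4%. The simulation gives 93.7% for that neighbour.

The rate constants come from no measurement; what happens was integrated by code.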